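The route rests on closing ring A at the C3=C4 bond (clerodane numbering), the alkene that is exocyclic to the C18–C19 γ-lactone and flanked by the C2 carbinol. On a ring-B monocycle, a spiro α-phosphono lactone at C5 (set by stereoretentive rhodium-carbenoid C–H insertion) faces a furfuryl alcohol at C1. In one flask the furfuryl cation is captured by a glycolaldehyde enediol bis-silyl ether, which delivers C2–C3 as an α-silyloxy aldehyde, and intramolecular Horner–Wadsworth–Emmons olefination then forms C3=C4: a formal [4+2] annulation. Ring B comes from an auxiliary-controlled Diels–Alder reaction, and Friedel–Crafts acylation closes the furan-fused cycloheptanone last.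

Key step: step 15

Remark: names use the clerodane numbering of the target (C1–C20; α is the face of ring B that carries C19 and C20); centres written without a descriptor in a SMILES string (C7/C8 in 11–25, C1/C2 in 20–26, the phosphonate carbon C4) are carried as mixtures and are reset in steps 17 and 18.

Step 1
Reactants: 1 5-hydroxyfuran-2(5H)-one; 2 (+)-menthol
Product: 3 (5S)-5-[(1S,2R,5S)-menthyloxy]furan-2(5H)-one
Conditions: neat, 100 °C, 20 h; crystallisation from light petroleum (mother liquor re-equilibrated with cat. TsOH)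
Reagents that add atoms: none
Why: Thermal acetalisation of the cyclic pseudo-acid; the acetal carbon epimerises and the (5S) epimer should crystallise selectively (crystallisation-induced asymmetric transformation), as its mirror image does from (−)-menthol.

Step 2
Reactants: 4 (E)-4-methoxypent-3-en-2-one
Product: 5 (E)-4-methoxy-2-(trimethylsilyloxy)penta-1,3-diene
Conditions: TMSOTf, Et3N, Et2O, 0 °C
Reagents that add atoms: trimethylsilyl trifluoromethanesulfonate, C[Si](C)(C)OS(=O)(=O)C(F)(F)F
Why: Soft enolisation of the acetyl methyl group (silyl enol ether formation) gives the cross-conjugated Danishefsky-type diene.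

Step 3
Reactants: 3 (5S)-5-menthyloxyfuran-2(5H)-one; 5 silyloxy diene
Product: 7 enone lactone acetal, via Diels–Alder adduct 6 (not isolated)
Conditions: toluene, 110 °C, sealed tube; then 0.1 M HCl, THF, 0 °C
Reagents that add atoms: none
Why: Normal-demand Diels–Alder reaction in which the nucleophilic CH2 terminus of the diene bonds to the butenolide β-carbon (future C5) and the diene approaches anti to the menthyloxy group, which sets C5 and C10 (cis, both H β) in absolute terms; mild acid then hydrolyses the silyl enol ether and eliminates methanol to the enone.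

Step 4
Reactants: 8 tert-butyl acetate
Product: 9 1-tert-butoxy-1-(tert-butyldimethylsilyloxy)ethene
Conditions: LiN(iPr)2, THF, −78 °C; TBSCl, DMPU, −78 °C → rt
Reagents that add atoms: tert-butyldimethylsilyl chloride, CC(C)(C)[Si](C)(C)Cl
Why: O-silylation of the lithium ester enolate (ketene silyl acetal formation).

Step 5
Reactants: 7 enone lactone acetal; 9 ketene silyl acetal
Product: 10 C7 silyl enol ether with quaternary C9
Conditions: 5 M LiClO4 in Et2O, rt
Reagents that add atoms: none
Why: Mukaiyama–Michael addition in concentrated ethereal LiClO4, a medium suited to β,β-disubstituted enones; attack on C9 from the convex β-face, anti to the cis-fused lactone acetal, sets the quaternary C9 (methyl α, acetate arm β), and the silyl group ends on the C7 enolate oxygen.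

Step 6
Reactants: 10 C7 silyl enol ether
Product: 11 7-oxo-8-methyl lactone acetal
Conditions: MeI, benzyltrimethylammonium fluoride, 4 Å molecular sieves, THF, 0 °C → rt
Reagents that add atoms: iodomethane, CI
Why: Fluoride-promoted regiospecific C-alkylation of the silyl enol ether puts the methyl group on C8 only; the C8 configuration is not relied on because it is equilibrated in step 17.

Step 7
Reactants: 11 7-oxo-8-methyl lactone acetal
Product: 12 7-hydroxy cis-fused γ-lactone
Conditions: NaBH4, KOH, MeOH/H2O, 0 °C → rt; then aq. HCl to pH 2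
Reagents that add atoms: none
Why: Hydroxide opens the pseudo-ester to the C1 carboxylate and the C19 aldehyde, NaBH4 reduces this aldehyde (faster than it can enolise) and the C7 ketone, and acid closes the cis-fused γ-lactone (reductive removal of the menthyloxy auxiliary); the C7 carbinol is re-oxidised later.

Step 8
Reactants: 12 7-hydroxy cis-fused γ-lactone
Product: 13 7-triethylsilyloxy γ-lactone
Conditions: TESCl, imidazole, DMAP (cat.), DMF, rt
Reagents that add atoms: chlorotriethylsilane, CC[Si](Cl)(CC)CC
Why: Silyl ether protection of the only free hydroxyl.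

Step 9
Reactants: 13 7-triethylsilyloxy γ-lactone; 14 furan
Product: 15 γ-hydroxy 2-furyl ketone
Conditions: furan, n-BuLi, THF, −78 → 0 °C; then 13, −78 °C; aq. NH4Cl
Reagents that add atoms: none
Why: Aryllithium addition to a γ-lactone stops at the lithium hemiketal and gives the γ-hydroxy ketone on work-up; the cis relationship of C5 and C10 is untouched because the hindered tertiary C10–H is not enolised.

Step 10
Reactants: 15 γ-hydroxy 2-furyl ketone; 16 (diethoxyphosphoryl)acetic acid
Product: 17 C19 (diethoxyphosphoryl)acetate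
Conditions: EDC·HCl, DMAP (cat.), CH2Cl2, 0 °C → rt
Reagents that add atoms: none
Why: Carbodiimide (Steglich) esterification of the primary alcohol, which is drained from the hemiketal equilibrium.

Step 11
Reactants: 17 C19 (diethoxyphosphoryl)acetate
Product: 18 C19 diazo(diethoxyphosphoryl)acetate
Conditions: 4-acetamidobenzenesulfonyl azide, DBU, MeCN, 0 °C
Reagents that add atoms: 4-acetamidobenzenesulfonyl azide, CC(=O)Nc1ccc(cc1)S(=O)(=O)N=[N+]=[N-]
Why: Regitz diazo transfer to the doubly activated methylene; DBU is far too weak to enolise the hindered aryl ketone at C10.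

Step 12
Reactants: 18 C19 diazo(diethoxyphosphoryl)acetate
Product: 19 spiro α-phosphono γ-lactone
Conditions: Rh2(O2CC7H15)4 (2 mol %), CH2Cl2, 40 °C, slow addition, high dilution
Reagents that add atoms: none
Why: Rhodium-carbenoid 1,5-insertion into the tertiary C5–H bond, the only C–H that can give a five-membered lactone, proceeds with retention and so creates the quaternary C5 with C19 α and the new C4–C5 bond β; C–H insertion of α-diazo-α-(diethoxyphosphoryl)acetates to α-phosphono γ-lactones is a known reaction type, and the 2-acylfuran is too electron-poor to compete.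

Step 13
Reactants: 19 spiro α-phosphono γ-lactone
Product: 20 furfuryl alcohol
Conditions: NaBH4, CeCl3·7H2O, MeOH/THF, −20 → 0 °C
Reagents that add atoms: none
Why: Luche-type 1,2-reduction of the aryl ketone leaves lactone, phosphonate and ester untouched; the carbinol configuration is irrelevant because C1 is ionised in step 15.

Step 14
Reactants: 21 (tert-butyldimethylsilyloxy)acetaldehyde
Product: 22 (Z)-1,2-bis(tert-butyldimethylsilyloxy)ethene
Conditions: TBSOTf, Et3N, CH2Cl2, 0 °C
Reagents that add atoms: tert-butyldimethylsilyl trifluoromethanesulfonate, CC(C)(C)[Si](C)(C)OS(=O)(=O)C(F)(F)F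
Why: Silyl triflate/amine enol silylation of the α-silyloxy aldehyde gives the enediol bis-silyl ether.

Step 15
Reactants: 20 furfuryl alcohol; 22 (Z)-1,2-bis(tert-butyldimethylsilyloxy)ethene
Product: 24 ring-A-closed α-alkylidene lactone, via α-silyloxy aldehyde 23 (not isolated)
Conditions: 22 (2 equiv), Bi(OTf)3 (5 mol %), CH2Cl2, −40 °C; then MeCN, LiCl, DBU, 0 °C → rt
Reagents that add atoms: none
Why: Bi(OTf)3 ionises the furfuryl alcohol to a 2-furylmethyl cation that is captured at carbon by the enediol bis-silyl ether, and loss of the silyl group from the resulting oxocarbenium ion leaves the α-silyloxy aldehyde 23 (C1–C2 bond made, C3 as CHO); LiCl/DBU then deprotonates the α-phosphono lactone at C4, and the carbanion adds to the C3 aldehyde and expels diethyl phosphate to give the C3=C4 alkene. The closest known reaction types are the Lewis-acid-catalysed SN1 substitution of π-activated alcohols by silyl enol ethers (Mukaiyama type) and the intramolecular Masamune–Roush Horner–Wadsworth–Emmons olefination of α-phosphono lactones. Ring A closes by 6-exo-trig addition of C4 to the C3 carbonyl followed by elimination, and the alkene geometry is dictated by the ring. The new centres C1 and C2 form without control and are deliberately not relied on: C1 is re-equilibrated through the C2 ketone in step 17 and C2 is set by reduction in step 18. The step needs cyclisation to win over elimination of the cation and over intermolecular aldol or olefination. The excess nucleophile at low temperature secures the first, and the gauche, equatorial placement of C4 (on C5) and of the C1 side chain (on C10) on ring B secures the second.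

Step 16
Reactants: 24 ring-A-closed α-alkylidene lactone
Product: 25 2,7-diol acid
Conditions: TFA/CH2Cl2/H2O (10:10:1), 0 °C → rt
Reagents that add atoms: none
Why: Acidolysis removes both silyl ethers and the tert-butyl ester in one operation (global deprotection).

Step 17
Reactants: 25 2,7-diol acid
Product: 27 equilibrated 2,7-dioxo acid, via unequilibrated dione acid 26 (not isolated)
Conditions: Dess–Martin periodinane, CH2Cl2, rt; then DBU (excess), rt
Reagents that add atoms: none
Why: Dess–Martin oxidation of both secondary alcohols followed by base equilibration through the C2 and C7 enolates: the furyl group at C1 should settle β (equatorial) because the α (axial) position is syn-axial to both C19H2 and C20H3, and the C8 methyl should settle α (equatorial) on the chair locked by the trans A/B fusion.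

Step 18
Reactants: 27 equilibrated 2,7-dioxo acid
Product: 28 2α,7α-diol acid
Conditions: NaBH4 (excess), CeCl3·7H2O, MeOH, −78 → −20 °C
Reagents that add atoms: none
Why: Luche reduction: hydride adds axially (β-face) to the C2 enone carbonyl to give the equatorial 2α-alcohol trans to the furyl group, and attacks C7 from the β-face because the α-face is blocked by the syn-axial C19H2 and C20H3 groups, giving the axial 7α-alcohol.

Step 19
Reactants: 28 2α,7α-diol acid
Product: 29 2α,7α-diacetate acid
Conditions: Ac2O, DMAP, pyridine, 40 °C; aq. NaHCO3 work-up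
Reagents that add atoms: acetic anhydride, CC(=O)OC(C)=O
Why: DMAP-catalysed acetylation of both alcohols; the mixed anhydride formed at the carboxylic acid is hydrolysed on work-up.

Step 20
Reactants: 29 2α,7α-diacetate acid
Product: 31 tetracyclic 2α,7α-diacetate, via acid chloride 30 (not isolated)
Conditions: (COCl)2, DMF (cat.), CH2Cl2, 0 °C; then SnCl4, CH2Cl2, −78 → −20 °C, high dilution
Reagents that add atoms: none
Why: Intramolecular Friedel–Crafts acylation at the furan 3-position (future C13), the only ring position the tethered acylium can reach, closes the cycloheptanone (ring C) between the peri-disposed equatorial arms on C1 and C9; no new stereocentre.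

Step 21
Reactants: 31 tetracyclic 2α,7α-diacetate
Product: 32 target CNP0182929.1
Conditions: K2CO3 (cat.), MeOH, 0 °C
Reagents that add atoms: none
Why: Base-catalysed transesterification removes the unhindered equatorial allylic C2 acetate, while the axial C7 acetate, flanked by the C8 methyl and syn-axial to C19 and C20, should survive.

Compound list
1 | 5-hydroxyfuran-2(5H)-one (racemic cyclic pseudo-acid) | O=C1C=CC(O)O1 | starting material
2 | (+)-menthol, (1S,2R,5S)-5-methyl-2-(propan-2-yl)cyclohexan-1-ol | CC(C)[C@H]1CC[C@H](C)C[C@@H]1O | starting material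
3 | (5S)-5-[(1S,2R,5S)-menthyloxy]furan-2(5H)-one | O=C1O[C@H](O[C@H]2C[C@@H](C)CC[C@@H]2C(C)C)C=C1 | intermediate
4 | (E)-4-methoxypent-3-en-2-one | CO/C(C)=C/C(C)=O | starting material
5 | (E)-4-methoxy-2-(trimethylsilyloxy)penta-1,3-diene | CO/C(C)=C/C(=C)O[Si](C)(C)C | intermediate
6 | Diels–Alder adduct: C7 trimethylsilyl enol ether (C7=C8), 9-methoxy-9-methyl (C9 epimers), on the cis-fused C1(=O)–O–C19 lactone acetal | O=C1O[C@H](O[C@H]3C[C@@H](C)CC[C@@H]3C(C)C)[C@H]2CC(O[Si](C)(C)C)=CC(C)(OC)[C@@H]12 | intermediate (not isolated)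
7 | enone lactone acetal: ring B 7-oxo, C8=C9, 9-methyl; cis-fused γ-lactone C10–C1(=O)–O–C19H(O-menthyl)–C5; 5β-H, 10β-H, (19S), menthyloxy anti to ring B | O=C1O[C@H](O[C@H]3C[C@@H](C)CC[C@@H]3C(C)C)[C@H]2CC(=O)C=C(C)[C@@H]12 | intermediate
8 | tert-butyl acetate | CC(=O)OC(C)(C)C | starting material
9 | 1-tert-butoxy-1-(tert-butyldimethylsilyloxy)ethene | C=C(OC(C)(C)C)O[Si](C)(C)C(C)(C)C | intermediate
10 | C7 tert-butyldimethylsilyl enol ether (C7=C8) of the 9α-methyl-9β-(tert-butoxycarbonylmethyl) lactone acetal | O=C1O[C@H](O[C@H]3C[C@@H](C)CC[C@@H]3C(C)C)[C@H]2CC(O[Si](C)(C)C(C)(C)C)=C[C@](C)(CC(=O)OC(C)(C)C)[C@@H]12 | intermediate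
11 | 7-oxo-8-methyl (C8 epimers) 9α-methyl-9β-(tert-butoxycarbonylmethyl) lactone acetal | O=C1O[C@H](O[C@H]3C[C@@H](C)CC[C@@H]3C(C)C)[C@H]2CC(=O)C(C)[C@](C)(CC(=O)OC(C)(C)C)[C@@H]12 | intermediate
12 | 7-hydroxy (C7, C8 epimers) cis-fused γ-lactone C10–C1(=O)–O–C19H2–C5 | O=C1OC[C@H]2CC(O)C(C)[C@](C)(CC(=O)OC(C)(C)C)[C@@H]12 | intermediate
13 | 7-triethylsilyl ether of 12 | O=C1OC[C@H]2CC(O[Si](CC)(CC)CC)C(C)[C@](C)(CC(=O)OC(C)(C)C)[C@@H]12 | intermediate
14 | furan | c1ccoc1 | starting material
15 | γ-hydroxy ketone: 10-(furan-2-carbonyl), 5-(hydroxymethyl, C19), 5β-H, 10β-H (in equilibrium with its hemiketal) | OC[C@H]1CC(O[Si](CC)(CC)CC)C(C)[C@](C)(CC(=O)OC(C)(C)C)[C@H]1C(=O)c2ccco2 | intermediate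
16 | (diethoxyphosphoryl)acetic acid | CCOP(=O)(OCC)CC(=O)O | starting material
17 | C19 (diethoxyphosphoryl)acetate of 15 | CCOP(=O)(OCC)CC(=O)OC[C@H]1CC(O[Si](CC)(CC)CC)C(C)[C@](C)(CC(=O)OC(C)(C)C)[C@H]1C(=O)c2ccco2 | intermediate
18 | C19 diazo(diethoxyphosphoryl)acetate of 15 | CCOP(=O)(OCC)C(=[N+]=[N-])C(=O)OC[C@H]1CC(O[Si](CC)(CC)CC)C(C)[C@](C)(CC(=O)OC(C)(C)C)[C@H]1C(=O)c2ccco2 | intermediate
19 | spiro lactone: 18,19-γ-lactone spiro at C5 (C19 α, C4 β), diethoxyphosphoryl on C4 (C4 epimers), 10-(furan-2-carbonyl) | CCOP(=O)(OCC)C1C(=O)OC[C@]12CC(O[Si](CC)(CC)CC)C(C)[C@](C)(CC(=O)OC(C)(C)C)[C@H]2C(=O)c3ccco3 | intermediate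
20 | furfuryl alcohol: C1 carbinol (C1 epimers) of 19 | CCOP(=O)(OCC)C1C(=O)OC[C@]12CC(O[Si](CC)(CC)CC)C(C)[C@](C)(CC(=O)OC(C)(C)C)[C@H]2C(O)c3ccco3 | intermediate
21 | (tert-butyldimethylsilyloxy)acetaldehyde | CC(C)(C)[Si](C)(C)OCC=O | starting material
22 | (Z)-1,2-bis(tert-butyldimethylsilyloxy)ethene | CC(C)(C)[Si](C)(C)O/C=C\O[Si](C)(C)C(C)(C)C | intermediate
23 | α-silyloxy aldehyde: C10–C1H(furan-2-yl)–C2H(OTBS)–C3HO on the spiro phosphono lactone (C1, C2 epimers) | CCOP(=O)(OCC)C1C(=O)OC[C@]12CC(O[Si](CC)(CC)CC)C(C)[C@](C)(CC(=O)OC(C)(C)C)[C@H]2C(c3ccco3)C(O[Si](C)(C)C(C)(C)C)C=O | intermediate (not isolated)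
24 | ring-A-closed product: C3=C4 18,19-olide, 2-OTBS and 1-(furan-2-yl) (C1, C2 epimers), 7-OTES, 9β-CH2CO2tBu, trans A/B fusion (10β-H) | CC[Si](CC)(CC)OC1C[C@@]23COC(=O)C2=CC(O[Si](C)(C)C(C)(C)C)C(c4ccco4)[C@@H]3[C@@](C)(CC(=O)OC(C)(C)C)C1C | intermediate
25 | 2,7-diol acid (C1, C2, C7, C8 epimers), 9β-carboxymethyl | OC1C[C@@]23COC(=O)C2=CC(O)C(c4ccco4)[C@@H]3[C@@](C)(CC(=O)O)C1C | intermediate
26 | 2,7-dioxo acid before equilibration (C1, C8 epimers) | O=C1C[C@@]23COC(=O)C2=CC(=O)C(c4ccco4)[C@@H]3[C@@](C)(CC(=O)O)C1C | intermediate (not isolated)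
27 | 2,7-dioxo acid: 1β-(furan-2-yl) (1α-H), 8α-methyl | O=C1C[C@@]23COC(=O)C2=CC(=O)[C@@H](c4ccco4)[C@@H]3[C@@](C)(CC(=O)O)[C@@H]1C | intermediate
28 | 2α,7α-diol acid | O[C@@H]1C[C@@]23COC(=O)C2=C[C@H](O)[C@@H](c4ccco4)[C@@H]3[C@@](C)(CC(=O)O)[C@@H]1C | intermediate
29 | 2α,7α-diacetate acid | CC(=O)O[C@@H]1C[C@@]23COC(=O)C2=C[C@H](OC(C)=O)[C@@H](c4ccco4)[C@@H]3[C@@](C)(CC(=O)O)[C@@H]1C | intermediate
30 | acid chloride of 29 | CC(=O)O[C@@H]1C[C@@]23COC(=O)C2=C[C@H](OC(C)=O)[C@@H](c4ccco4)[C@@H]3[C@@](C)(CC(=O)Cl)[C@@H]1C | intermediate (not isolated)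
31 | tetracyclic 2α,7α-diacetate: C12 ketone bonded to furan C13 (ring C closed) | CC(=O)O[C@@H]1C[C@@]23COC(=O)C2=C[C@H](OC(C)=O)[C@H]2c4occc4C(=O)C[C@@](C)([C@@H]1C)[C@@H]23 | intermediate
32 | CNP0182929.1: 7α-acetoxy-2α-hydroxy-12-oxo-1β,16-cyclo furano-clerodane 3-en-18,19-olide (1α-H, 10β-H, 8α-Me, 9α-Me) | CC(=O)O[C@@H]1C[C@@]23COC(=O)C2=C[C@H](O)[C@H]2c4occc4C(=O)C[C@@](C)([C@@H]1C)[C@@H]23 | target

Total step count: 21. Longest linear sequence: 18 steps (1, 3, 5–13, 15–21).

Steps most likely to fail

Step 15. The furfuryl cation may lose the C10 proton or alkylate a second furan before it is captured, and the α-silyloxy aldehyde may oligomerise before it is olefinated. The fallback sets out from 20 and comes back at 24. BF3·OEt2-promoted SN1 allylation of 20 with (Z)-tributyl[3-(tert-butyldimethylsilyloxy)prop-2-en-1-yl]stannane (γ-attack; reagent from allyl tert-butyldimethylsilyl ether, s-BuLi and Bu3SnCl) should give the 2-silyloxybut-3-enyl compound F1. Horner–Wadsworth–Emmons methylenation of F1 with aqueous formaldehyde and K2CO3 should give the α-methylene lactone diene F2. Ring-closing metathesis of F2 (second-generation Hoveyda–Grubbs catalyst, toluene, 80 °C) should then close ring A at the same C3=C4 bond and deliver 24.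

Step 12. The carbenoid may be diverted (carbonyl ylide formation with the ketone, β-lactone formation, dimerisation) instead of inserting into the hindered C5–H bond. The fallback sets out from 15 and comes back at 19. Dess–Martin oxidation of 15 should give the keto aldehyde F3. Stork enamine alkylation (pyrrolidine; methyl bromoacetate; aqueous hydrolysis) should build the quaternary C5 with the electrophile entering trans to the furoyl group on C10, giving the aldehyde ester F4. NaBH4 at −78 °C should reduce only the aldehyde, and the hydroxy ester should lactonise to the spiro lactone F5. Deprotonation with LiN(iPr)2, trapping with ClP(OEt)2 and oxidation with H2O2 should then install the phosphonate and give 19.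

Step 20. Intermolecular acylation at the free α′-position of the furan (C15) and acid-induced furan decomposition may outrun seven-membered ring closure. The fallback sets out from 29 and comes back at 31. Bromination with NBS (THF, −78 °C) should block C15 and give the bromofuran acid F6. The same acid chloride/SnCl4 cyclisation should then give the brominated tetracycle F7. Radical hydrodebromination (Bu3SnH, AIBN, benzene, 80 °C) should return 31.

Further compounds
F1 | step 15 | 2-(tert-butyldimethylsilyloxy)but-3-en-1-yl compound: C10–C1H(furan-2-yl)–C2H(OTBS)–CH=CH2 on the spiro phosphono lactone (C1, C2 epimers) | CCOP(=O)(OCC)C1C(=O)OC[C@]12CC(O[Si](CC)(CC)CC)C(C)[C@](C)(CC(=O)OC(C)(C)C)[C@H]2C(c3ccco3)C(O[Si](C)(C)C(C)(C)C)C=C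
F2 | step 15 | α-methylene spiro lactone diene (C4=CH2 and C2-vinyl) | C=C1C(=O)OC[C@]12CC(O[Si](CC)(CC)CC)C(C)[C@](C)(CC(=O)OC(C)(C)C)[C@H]2C(c3ccco3)C(O[Si](C)(C)C(C)(C)C)C=C
F3 | step 12 | keto aldehyde: C19 aldehyde on C5 (5β-H), 10-(furan-2-carbonyl) | O=C[C@H]1CC(O[Si](CC)(CC)CC)C(C)[C@](C)(CC(=O)OC(C)(C)C)[C@H]1C(=O)c2ccco2
F4 | step 12 | quaternary aldehyde ester: C5 bearing CHO (C19, α) and CH2CO2Me (C4–C18, β) | COC(=O)C[C@]1(C=O)CC(O[Si](CC)(CC)CC)C(C)[C@](C)(CC(=O)OC(C)(C)C)[C@H]1C(=O)c2ccco2
F5 | step 12 | spiro 18,19-γ-lactone without phosphonate, 10-(furan-2-carbonyl) | O=C1C[C@]2(CO1)CC(O[Si](CC)(CC)CC)C(C)[C@](C)(CC(=O)OC(C)(C)C)[C@H]2C(=O)c3ccco3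
F6 | step 20 | 1β-(5-bromofuran-2-yl) 2α,7α-diacetate acid | CC(=O)O[C@@H]1C[C@@]23COC(=O)C2=C[C@H](OC(C)=O)[C@@H](c4ccc(Br)o4)[C@@H]3[C@@](C)(CC(=O)O)[C@@H]1C
F7 | step 20 | 15-bromo tetracyclic 2α,7α-diacetate | CC(=O)O[C@@H]1C[C@@]23COC(=O)C2=C[C@H](OC(C)=O)[C@H]2c4oc(Br)cc4C(=O)C[C@@](C)([C@@H]1C)[C@@H]23
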